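**Retrosynthetic overview**

- Ring numbering used below: C-1 ring C=O, C-2 oxirane carbon bearing CH3, C-3 oxirane CH, C-4 CH2, C-5 CH bearing the side chain, C-6 CH bearing the 3-methylbutanoate.
- Enabling feature: the C-1 carbonyl is flanked by C-2 and C-6, and C-3 (at aldehyde oxidation level, as the oxirane carbon) stands 1,3 to C-5. The carbocycle is therefore a ketone α,α′-bis-nucleophile (C-2/C-1/C-6) joined to an enal (C-3/C-4/C-5): C-5–C-6 by Michael addition and C-2–C-3 by aldol condensation, in one amine-catalysed [3+3] annulation that sets C-5.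
- Late disconnections: tertiary allylic hydroperoxide from a prenyl ketone by Schenck ene reaction; side-chain ketone from a 1-bromovinyl handle by Nozaki–Hiyama–Kishi coupling and oxidation; oxirane by hydroxyl-directed epoxidation of the C-1 allylic alcohol; C-6 ester by α′-acyloxylation.
- Ring order: the cyclohex-2-enone first (key step), the oxirane second; C-6, the temporary C-1 carbinol, C-2 and C-3 are all relayed from C-5.

Key step: step 3

Remark: compounds 1, 4, 6, 10 and 14 and the (S)-diarylprolinol silyl ether catalyst are taken as commercial; ring atoms are numbered as in the overview.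

**Route**

Step 1
Reactants: 1 acrolein (prop-2-enal)
Product: 3 2-bromoprop-2-enal, via 2,3-dibromopropanal 2 (not isolated)
Conditions: Br2, CH2Cl2, −78 °C; then Et3N, −78 to 0 °C; used as a cold solution
Reagents that add atoms: bromine, BrBr
Why: Bromine adds across the alkene and triethylamine then removes the acidic α-hydrogen of the dibromide with loss of the β-bromide (bromination–dehydrobromination, E1cB), which should leave the 2-bromoenal; no stereocenter is formed.

Step 2
Reactants: 3 2-bromoprop-2-enal; 4 (triphenylphosphoranylidene)acetaldehyde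
Product: 5 (2E)-4-bromopenta-2,4-dienal
Conditions: CH2Cl2, 0 °C to rt, slight deficit of 4
Reagents that add atoms: none
Why: Wittig olefination with the formyl-stabilized ylide is (E)-selective, and the α-bromo aldehyde of 3 is more electrophilic than the vinylogous aldehyde of 5, which should limit a second homologation.

Step 3
Reactants: 5 (2E)-4-bromopenta-2,4-dienal; 6 tert-butyl 3-oxopentanoate
Product: 9 (5R)-5-(1-bromoethenyl)-2-methylcyclohex-2-en-1-one, via Michael adduct 7 (not isolated), via cyclized tert-butyl keto ester 8 (not isolated)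
Conditions: (S)-2-{bis[3,5-bis(trifluoromethyl)phenyl](trimethylsilyloxy)methyl}pyrrolidine (10 mol %), PhCO2H (10 mol %), toluene, 0 °C to rt; then TsOH·H2O (20 mol %), 80 °C, same flask
Reagents that add atoms: none
Why: The amine condenses with 5 to an (E) dienyl iminium ion, the enol of 6 adds to its β-carbon to make the C-5–C-6 bond and hydrolysis releases 7; TsOH then enolizes the ethyl ketone toward its CH2, which attacks the aldehyde and dehydrates to 8 (C-2–C-3 bond), and the tert-butyl ester is finally lost as 2-methylpropene with decarboxylation. The closest known reaction type is the diarylprolinol silyl ether catalysed Michael addition of tert-butyl β-keto esters to enals followed by acid-mediated aldol condensation and decarboxylation to 5-substituted cyclohex-2-enones, an organocatalytic [3+3] annulation of the Robinson kind. The carbocycle closes by a 6-(enolendo)-exo-trig aldol condensation. C-5 is the only stereocenter that survives and it is set by the catalyst: the diaryl(silyloxy)methyl group shields one face of the s-trans iminium ion, the enol enters from the other face and the (R) configuration should result, while the ester-bearing center of 7 and 8 is erased on decarboxylation. The step needs 1,4- and not 1,6-addition to the dienal, which should be favoured kinetically by the larger LUMO coefficient at the carbon next to the iminium unit and by the inductively deactivating bromine on the distal alkene, and it needs ring closure from the ethyl side only, which is secured because the other α-carbon could close nothing but a four-membered ring.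

Step 4
Reactants: 9 (5R)-5-(1-bromoethenyl)-2-methylcyclohex-2-en-1-one; 10 3-methylbutanoic acid (excess)
Product: 11 (1S,6R)-6-(1-bromoethenyl)-3-methyl-2-oxocyclohex-3-en-1-yl 3-methylbutanoate
Conditions: Mn(OAc)3·2H2O (3 equiv), benzene, reflux with azeotropic removal of water and AcOH
Reagents that add atoms: none
Why: Mn(OAc)3-mediated α′-acyloxylation of an enone: the enolate of trivalent manganese formed at C-6 transfers a carboxylate ligand (exchanged for 3-methylbutanoate) to carbon anti to the neighbouring bromovinyl group, and any cis epimer can equilibrate through the enol, so C-6 should end trans to C-5.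

Step 5
Reactants: 11 (1S,6R)-6-(1-bromoethenyl)-3-methyl-2-oxocyclohex-3-en-1-yl 3-methylbutanoate
Product: 12 (1S,2S,6R)-6-(1-bromoethenyl)-2-hydroxy-3-methylcyclohex-3-en-1-yl 3-methylbutanoate
Conditions: NaBH4, CeCl3·7H2O, MeOH, −78 °C
Reagents that add atoms: none
Why: Luche reduction: CeCl3-assisted 1,2-hydride addition should occur axially on the half-chair that keeps the C-5 and C-6 substituents equatorial, giving the equatorial C-1 alcohol cis to the bromovinyl group and trans to the ester, with the ester and both alkenes untouched.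

Step 6
Reactants: 12 (1S,2S,6R)-6-(1-bromoethenyl)-2-hydroxy-3-methylcyclohex-3-en-1-yl 3-methylbutanoate
Product: 13 (1R,2R,3S,4R,6S)-4-(1-bromoethenyl)-2-hydroxy-1-methyl-7-oxabicyclo[4.1.0]heptan-3-yl 3-methylbutanoate
Conditions: VO(acac)2 (cat.), t-BuOOH (in decane), CH2Cl2, 0 °C to rt
Reagents that add atoms: tert-butyl hydroperoxide, CC(C)(C)OO
Why: Hydroxyl-directed epoxidation: the vanadate ester of the allylic alcohol delivers oxygen to the ring alkene on the face of the hydroxyl group, so C-2 and C-3 are set with the oxirane cis to the carbinol and hence cis to the C-5 substituent, while the electron-poor bromoalkene is inert.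

Step 7
Reactants: 14 4-methylpent-3-en-1-ol
Product: 15 4-methylpent-3-enal
Conditions: Dess–Martin periodinane, pyridine, CH2Cl2, 0 °C; used at once as a solution
Reagents that add atoms: none
Why: Dess–Martin oxidation of the primary alcohol under buffered conditions should give the aldehyde without moving the trisubstituted alkene into conjugation.

Step 8
Reactants: 13 (1R,2R,3S,4R,6S)-4-(1-bromoethenyl)-2-hydroxy-1-methyl-7-oxabicyclo[4.1.0]heptan-3-yl 3-methylbutanoate; 15 4-methylpent-3-enal
Product: 16 (1R,2R,3S,4S,6S)-2-hydroxy-4-(3-hydroxy-6-methylhepta-1,5-dien-2-yl)-1-methyl-7-oxabicyclo[4.1.0]heptan-3-yl 3-methylbutanoate (both epimers at the side-chain carbinol)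
Conditions: CrCl2 (4 equiv), NiCl2 (2 mol %), DMF, rt
Reagents that add atoms: none
Why: Nozaki–Hiyama–Kishi coupling: zerovalent nickel inserts into the vinyl bromide, transmetalation gives a vinyl species of trivalent chromium that adds only to the aldehyde and tolerates the free hydroxyl, the ester and the oxirane; the new carbinol center is formed without control and is removed in step 9.

Step 9
Reactants: 16 (1R,2R,3S,4S,6S)-2-hydroxy-4-(3-hydroxy-6-methylhepta-1,5-dien-2-yl)-1-methyl-7-oxabicyclo[4.1.0]heptan-3-yl 3-methylbutanoate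
Product: 17 (1S,3S,4S,6S)-1-methyl-4-(6-methyl-3-oxohepta-1,5-dien-2-yl)-2-oxo-7-oxabicyclo[4.1.0]heptan-3-yl 3-methylbutanoate
Conditions: Dess–Martin periodinane (3 equiv), pyridine, CH2Cl2, 0 °C to rt
Reagents that add atoms: none
Why: Dess–Martin oxidation of both secondary alcohols should give the ring α,β-epoxy ketone and the side-chain α-methylene ketone in one operation, the pyridine buffer guarding against oxirane opening, epimerization at C-6 and conjugation of the β,γ-alkene.

Step 10
Reactants: 17 (1S,3S,4S,6S)-1-methyl-4-(6-methyl-3-oxohepta-1,5-dien-2-yl)-2-oxo-7-oxabicyclo[4.1.0]heptan-3-yl 3-methylbutanoate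
Product: 18 (1S,3S,4S,6S)-4-[(4E)-6-hydroperoxy-6-methyl-3-oxohepta-1,4-dien-2-yl]-1-methyl-2-oxo-7-oxabicyclo[4.1.0]heptan-3-yl 3-methylbutanoate (CNP0241468.1)
Conditions: O2, tetraphenylporphyrin (cat.), visible light, CH2Cl2, −20 °C
Reagents that add atoms: oxygen, O=O
Why: Schenck ene reaction: singlet oxygen attacks only the electron-rich trisubstituted alkene and should abstract an allylic hydrogen from the CH2 next to the ketone, the usual preference of β,γ-unsaturated carbonyl compounds, so the double bond moves into conjugation as the (E)-enone and the tertiary hydroperoxide forms; no ring stereocenter is touched.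

**Compound list**

1 | acrolein (prop-2-enal) | C=CC=O | starting material
2 | 2,3-dibromopropanal (racemic; not isolated) | O=CC(Br)CBr | intermediate
3 | 2-bromoprop-2-enal | C=C(Br)C=O | intermediate
4 | (triphenylphosphoranylidene)acetaldehyde | O=CC=P(c1ccccc1)(c1ccccc1)c1ccccc1 | starting material
5 | (2E)-4-bromopenta-2,4-dienal | C=C(Br)/C=C/C=O | intermediate
6 | tert-butyl 3-oxopentanoate | CCC(=O)CC(=O)OC(C)(C)C | starting material
7 | tert-butyl (3R)-3-(1-bromoethenyl)-5-oxo-2-propanoylpentanoate (Michael adduct; both epimers at C-2; not isolated) | C=C(Br)[C@@H](C(C(=O)CC)C(=O)OC(C)(C)C)CC=O | intermediate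
8 | tert-butyl (6R)-6-(1-bromoethenyl)-3-methyl-2-oxocyclohex-3-ene-1-carboxylate (both epimers at C-1; not isolated) | C=C(Br)[C@@H]1CC=C(C)C(=O)C1C(=O)OC(C)(C)C | intermediate
9 | (5R)-5-(1-bromoethenyl)-2-methylcyclohex-2-en-1-one | C=C(Br)[C@@H]1CC=C(C)C(=O)C1 | intermediate
10 | 3-methylbutanoic acid | CC(C)CC(=O)O | starting material
11 | (1S,6R)-6-(1-bromoethenyl)-3-methyl-2-oxocyclohex-3-en-1-yl 3-methylbutanoate | C=C(Br)[C@@H]1CC=C(C)C(=O)[C@H]1OC(=O)CC(C)C | intermediate
12 | (1S,2S,6R)-6-(1-bromoethenyl)-2-hydroxy-3-methylcyclohex-3-en-1-yl 3-methylbutanoate | C=C(Br)[C@@H]1CC=C(C)[C@H](O)[C@H]1OC(=O)CC(C)C | intermediate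
13 | (1R,2R,3S,4R,6S)-4-(1-bromoethenyl)-2-hydroxy-1-methyl-7-oxabicyclo[4.1.0]heptan-3-yl 3-methylbutanoate | C=C(Br)[C@@H]1C[C@@H]2O[C@]2(C)[C@H](O)[C@H]1OC(=O)CC(C)C | intermediate
14 | 4-methylpent-3-en-1-ol | CC(C)=CCCO | starting material
15 | 4-methylpent-3-enal | CC(C)=CCC=O | intermediate
16 | (1R,2R,3S,4S,6S)-2-hydroxy-4-(3-hydroxy-6-methylhepta-1,5-dien-2-yl)-1-methyl-7-oxabicyclo[4.1.0]heptan-3-yl 3-methylbutanoate (both epimers at the side-chain carbinol) | C=C(C(O)CC=C(C)C)[C@@H]1C[C@@H]2O[C@]2(C)[C@H](O)[C@H]1OC(=O)CC(C)C | intermediate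
17 | (1S,3S,4S,6S)-1-methyl-4-(6-methyl-3-oxohepta-1,5-dien-2-yl)-2-oxo-7-oxabicyclo[4.1.0]heptan-3-yl 3-methylbutanoate | C=C(C(=O)CC=C(C)C)[C@@H]1C[C@@H]2O[C@]2(C)C(=O)[C@H]1OC(=O)CC(C)C | intermediate
18 | (1S,3S,4S,6S)-4-[(4E)-6-hydroperoxy-6-methyl-3-oxohepta-1,4-dien-2-yl]-1-methyl-2-oxo-7-oxabicyclo[4.1.0]heptan-3-yl 3-methylbutanoate (CNP0241468.1) | C=C(C(=O)/C=C/C(C)(C)OO)[C@@H]1C[C@@H]2O[C@]2(C)C(=O)[C@H]1OC(=O)CC(C)C | target

**Step count and risks**

Total step count: 10. Longest linear sequence: 9 steps (steps 1, 2, 3, 4, 5, 6, 8, 9, 10).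

Steps most likely to fail:

1. Step 3. Conjugate addition of the keto ester enol at the terminal carbon of the dienyl iminium ion (1,6-addition) and oligomerization of the bromodiene may compete with the wanted 1,4-addition. The fallback sets out from 6 and comes back at 9. Wittig reaction of commercial 3-(trimethylsilyl)prop-2-ynal with 4 gives (2E)-5-(trimethylsilyl)pent-2-en-4-ynal F1, whose silyl-capped alkyne offers no accessible remote position. The same amine-catalysed Michael addition and acid-mediated aldol condensation–decarboxylation with 6 gives (5R)-2-methyl-5-[(trimethylsilyl)ethynyl]cyclohex-2-en-1-one F2. K2CO3 in MeOH removes the silyl group to give (5R)-5-ethynyl-2-methylcyclohex-2-en-1-one F3. Markovnikov hydrobromination of the terminal alkyne with tetraethylammonium hydrogen dibromide in CH2Cl2 then gives 9.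

2. Step 8. Oxidative addition into the hindered, α-branched vinyl bromide may be slow, so that protodebromination, acyl migration from the C-6 oxygen to the neighbouring chromium alkoxide, and isomerization of the β,γ-unsaturated aldehyde take over. The fallback sets out from 13 and comes back at 17. Pd(PPh3)4-catalysed exchange with hexamethylditin converts the bromide into (1R,2R,3S,4R,6S)-2-hydroxy-1-methyl-4-[1-(trimethylstannyl)ethenyl]-7-oxabicyclo[4.1.0]heptan-3-yl 3-methylbutanoate F4. Carbonylative Stille coupling of F4 with 1-chloro-3-methylbut-2-ene under CO (Pd2(dba)3, triphenylarsine) gives (1R,2R,3S,4S,6S)-2-hydroxy-1-methyl-4-(6-methyl-3-oxohepta-1,5-dien-2-yl)-7-oxabicyclo[4.1.0]heptan-3-yl 3-methylbutanoate F5 directly at the ketone oxidation level. Dess–Martin oxidation of the remaining ring carbinol gives 17.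

3. Step 4. Facial control at C-6 may be poor, and acetate may be transferred in place of 3-methylbutanoate. The fallback sets out from 9 and comes back at 11. Kinetic deprotonation with lithium diisopropylamide (THF, −78 °C) gives lithium (6R)-6-(1-bromoethenyl)-3-methylcyclohexa-1,3-dien-2-olate F6. Oxygen transfer from 2-(phenylsulfonyl)-3-phenyloxaziridine anti to the bromovinyl group, with an acetic acid quench, gives (5R,6S)-5-(1-bromoethenyl)-6-hydroxy-2-methylcyclohex-2-en-1-one F7. Acylation with 3-methylbutanoyl chloride, pyridine and DMAP gives 11.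

Further compounds
F1 | step 3 | (2E)-5-(trimethylsilyl)pent-2-en-4-ynal | C[Si](C)(C)C#C/C=C/C=O
F2 | step 3 | (5R)-2-methyl-5-[(trimethylsilyl)ethynyl]cyclohex-2-en-1-one | C[Si](C)(C)C#C[C@@H]1CC=C(C)C(=O)C1
F3 | step 3 | (5R)-5-ethynyl-2-methylcyclohex-2-en-1-one | C#C[C@@H]1CC=C(C)C(=O)C1
F4 | step 8 | (1R,2R,3S,4R,6S)-2-hydroxy-1-methyl-4-[1-(trimethylstannyl)ethenyl]-7-oxabicyclo[4.1.0]heptan-3-yl 3-methylbutanoate | C=C([Sn](C)(C)C)[C@@H]1C[C@@H]2O[C@]2(C)[C@H](O)[C@H]1OC(=O)CC(C)C
F5 | step 8 | (1R,2R,3S,4S,6S)-2-hydroxy-1-methyl-4-(6-methyl-3-oxohepta-1,5-dien-2-yl)-7-oxabicyclo[4.1.0]heptan-3-yl 3-methylbutanoate | C=C(C(=O)CC=C(C)C)[C@@H]1C[C@@H]2O[C@]2(C)[C@H](O)[C@H]1OC(=O)CC(C)C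
F6 | step 4 | lithium (6R)-6-(1-bromoethenyl)-3-methylcyclohexa-1,3-dien-2-olate | C=C(Br)[C@@H]1CC=C(C)C(O[Li])=C1
F7 | step 4 | (5R,6S)-5-(1-bromoethenyl)-6-hydroxy-2-methylcyclohex-2-en-1-one | C=C(Br)[C@@H]1CC=C(C)C(=O)[C@H]1O
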